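The route opens ring C at C3=C4: because C3 carries the syringate oxygen and C4 is the methylene on ring A, that bond can be drawn as an enol-ester alkene. Ring-closing metathesis between a ring A vinyl group and a 1-(aroyloxy)vinyl group on C2 closes ring C in one operation with the ester already in place, so no hindered flavan-3-ol is ever acylated. The precursor is a perbenzylated (R)-configured aryl ether in which the C2 oxygen links the 3,4-dioxygenated benzylic carbon, bearing the enol syringate, to a 2-vinylphenol. C2 then directs a final hydrogenation that sets C3 cis and strips every benzyl group.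

Key step: step 8

Assumption: in step 3 the ligand enantiomer is the one that adds the alkynyl group to the Re face of the aldehyde (S carbinol 7); this sense is to be confirmed on 7 by Mosher ester analysis before the material is carried on.

Step 1
Reactants: 1 2,4,6-trihydroxybenzaldehyde
Product: 2 2,4-bis(benzyloxy)-6-hydroxybenzaldehyde
Conditions: BnBr (2.05 equiv), K2CO3 (2.2 equiv), DMF, 0 °C to rt
Reagents that add atoms: benzyl bromide, BrCc1ccccc1
Why: Williamson etherification in which the para OH and one ortho OH are alkylated while the remaining ortho OH, hydrogen-bonded to the formyl group, resists a limited amount of benzyl bromide.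

Step 2
Reactants: 2 2,4-bis(benzyloxy)-6-hydroxybenzaldehyde
Product: 3 3,5-bis(benzyloxy)-2-vinylphenol
Conditions: Ph3PCH3Br (2.5 equiv), KOtBu (2.4 equiv), THF, 0 °C to rt; aq NH4Cl
Reagents that add atoms: methyltriphenylphosphonium bromide, C[P+](c1ccccc1)(c1ccccc1)c1ccccc1.[Br-]
Why: Wittig methylenation of a salicylaldehyde, in which one equivalent of ylide is spent on the phenol and the excess converts the formyl group into the vinyl group, so that no strong base is needed once C2 exists.

Step 3
Reactants: 4 3,4-bis(benzyloxy)benzaldehyde; 5 trimethylsilylacetylene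
Product: 7 (S)-1-[3,4-bis(benzyloxy)phenyl]-3-(trimethylsilyl)prop-2-yn-1-ol, via alkynylzinc 6 (not isolated)
Conditions: 5 (3 equiv), Me2Zn (3 equiv), ProPhenol ligand (10 mol %), Ph3P=O (20 mol %), toluene, 4 °C; aq NH4Cl
Reagents that add atoms: none
Why: Catalytic enantioselective alkynylation of an aromatic aldehyde with a dinuclear zinc–ProPhenol catalyst (Trost alkynylation), in which the chiral dizinc pocket delivers the alkynyl group of 6 to the Re face of the aldehyde and so sets the S carbinol centre under ligand control.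

Step 4
Reactants: 7 (S)-1-[3,4-bis(benzyloxy)phenyl]-3-(trimethylsilyl)prop-2-yn-1-ol
Product: 8 (R)-1-[3,4-bis(benzyloxy)phenyl]prop-2-yn-1-ol
Conditions: K2CO3 (0.5 equiv), MeOH, 0 °C to rt
Reagents that add atoms: none
Why: Methoxide-mediated protodesilylation of the alkynylsilane, done at the alcohol stage so that base never meets the later aryl ether; the carbinol centre is untouched and only its descriptor changes, because ethynyl ranks below aryl.

Step 5
Reactants: 8 (R)-1-[3,4-bis(benzyloxy)phenyl]prop-2-yn-1-ol; 3 3,5-bis(benzyloxy)-2-vinylphenol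
Product: 9 (S)-1,5-bis(benzyloxy)-3-{1-[3,4-bis(benzyloxy)phenyl]prop-2-yn-1-yloxy}-2-vinylbenzene
Conditions: PPh3, DIAD (slow addition), toluene, −20 °C to 0 °C
Reagents that add atoms: none
Why: Mitsunobu etherification, in which the phenoxide of 3 displaces the oxyphosphonium group by SN2 with inversion and turns the R carbinol into the S ether that has the spatial arrangement of C2 in the target, with low temperature and a non-polar solvent disfavouring ionization of the electron-rich benzylic centre.

Step 6
Reactants: 10 syringic acid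
Product: 12 4-(benzyloxy)-3,5-dimethoxybenzoic acid, via benzyl ester 11 (not isolated)
Conditions: BnBr (2.3 equiv), K2CO3, DMF, 60 °C; then NaOH, MeOH–H2O, 60 °C; HCl
Reagents that add atoms: benzyl bromide, BrCc1ccccc1; sodium hydroxide, [Na+].[OH-] (its oxygen becomes the acid OH)
Why: Williamson benzylation of phenol and carboxylic acid followed by saponification of the benzyl ester in the same flask, which leaves the benzyl ether in place.

Step 7
Reactants: 9 (S)-1,5-bis(benzyloxy)-3-{1-[3,4-bis(benzyloxy)phenyl]prop-2-yn-1-yloxy}-2-vinylbenzene; 12 4-(benzyloxy)-3,5-dimethoxybenzoic acid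
Product: 13 (R)-3-[3,4-bis(benzyloxy)phenyl]-3-[3,5-bis(benzyloxy)-2-vinylphenoxy]prop-1-en-2-yl 4-(benzyloxy)-3,5-dimethoxybenzoate
Conditions: [RuCl2(p-cymene)]2 (2.5 mol %), P(2-furyl)3 (5 mol %), Na2CO3 (10 mol %), toluene, 50–60 °C, dark
Reagents that add atoms: none
Why: Ruthenium-catalysed Markovnikov hydro-acyloxylation of a terminal alkyne (Goossen conditions), in which the carboxylate attacks the internal carbon of the ruthenium-bound alkyne and gives the 1-acyloxyvinyl group under buffered, near-neutral conditions that leave C2 alone (the descriptor becomes R only because the oxygenated vinyl carbon outranks aryl).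

Step 8
Reactants: 13 (R)-3-[3,4-bis(benzyloxy)phenyl]-3-[3,5-bis(benzyloxy)-2-vinylphenoxy]prop-1-en-2-yl 4-(benzyloxy)-3,5-dimethoxybenzoate
Product: 14 (2R)-5,7-bis(benzyloxy)-2-[3,4-bis(benzyloxy)phenyl]-2H-chromen-3-yl 4-(benzyloxy)-3,5-dimethoxybenzoate
Conditions: (H2IMes)(PCy3)Cl2Ru=CHPh (second-generation Grubbs catalyst, 10 mol % in two portions), 1,4-benzoquinone (20 mol %), toluene (0.005 M), 60 °C, argon sparge, dark
Reagents that add atoms: none
Why: The ruthenium benzylidene exchanges onto the ring A vinyl group, since the geminally substituted, electron-poor enol ester is not a loading site, and the resulting arylidene adds across the 1-acyloxyvinyl group to a ruthenacyclobutane whose cycloreversion forms C3=C4 and releases Ru=CH2, which re-enters the cycle with loss of ethylene (Chauvin mechanism). The closest known reactions are ring-closing metathesis of allyl 2-vinylaryl ethers to 2H-chromenes and ring closure onto heteroatom-substituted 1,1-disubstituted alkenes such as acyclic enol ethers and silyl enol ethers, of which the enol ester partner is an extension within the same reaction type. Ring C closes as a six-membered ring between the styrene carbon (C4) and the oxygen-bearing vinyl carbon (C3), with the new alkene inside the ring and both terminal CH2 groups leaving as ethylene. No stereocentre is formed and C2 is a spectator: neutral conditions, moderate temperature and exclusion of light keep the chromene from opening by oxa-6π electrocyclization, and 1,4-benzoquinone intercepts ruthenium hydrides that could move the double bond to C2=C3. The selectivity needed is ring closure over intermolecular styrene dimerization, which high dilution, the six-membered ring size, removal of ethylene and the inability of the hindered enol ester to homodimerize should secure.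

Step 9
Reactants: 14 (2R)-5,7-bis(benzyloxy)-2-[3,4-bis(benzyloxy)phenyl]-2H-chromen-3-yl 4-(benzyloxy)-3,5-dimethoxybenzoate
Product: 15 (2R,3R)-2-(3,4-dihydroxyphenyl)-5,7-dihydroxychroman-3-yl 4-hydroxy-3,5-dimethoxybenzoate
Conditions: H2 (1 atm), Pd/C (10 wt % Pd), THF–MeOH, rt
Reagents that add atoms: none
Why: Heterogeneous catalytic hydrogenation, in which syn addition of H2 to the C3=C4 enol ester from the face opposite the pseudoaxial C2 aryl group sets C3 as R (2,3-cis, as in hydrogenation of flav-3-enes) while the same catalyst removes the five benzyl ethers by hydrogenolysis; saturation and debenzylation run side by side, so no single intermediate is defined.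

Compound list
1 | 2,4,6-trihydroxybenzaldehyde | O=Cc1c(O)cc(O)cc1O | starting material
2 | 2,4-bis(benzyloxy)-6-hydroxybenzaldehyde | O=Cc1c(O)cc(OCc2ccccc2)cc1OCc1ccccc1 | intermediate
3 | 3,5-bis(benzyloxy)-2-vinylphenol | C=Cc1c(O)cc(OCc2ccccc2)cc1OCc1ccccc1 | intermediate
4 | 3,4-bis(benzyloxy)benzaldehyde | O=Cc1ccc(OCc2ccccc2)c(OCc2ccccc2)c1 | starting material
5 | trimethylsilylacetylene | C#C[Si](C)(C)C | starting material
6 | methyl[(trimethylsilyl)ethynyl]zinc | C[Zn]C#C[Si](C)(C)C | intermediate
7 | (S)-1-[3,4-bis(benzyloxy)phenyl]-3-(trimethylsilyl)prop-2-yn-1-ol | O[C@H](C#C[Si](C)(C)C)c1ccc(OCc2ccccc2)c(OCc2ccccc2)c1 | intermediate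
8 | (R)-1-[3,4-bis(benzyloxy)phenyl]prop-2-yn-1-ol | O[C@H](C#C)c1ccc(OCc2ccccc2)c(OCc2ccccc2)c1 | intermediate
9 | (S)-1,5-bis(benzyloxy)-3-{1-[3,4-bis(benzyloxy)phenyl]prop-2-yn-1-yloxy}-2-vinylbenzene | C=Cc1c(OCc2ccccc2)cc(OCc2ccccc2)cc1O[C@@H](C#C)c1ccc(OCc2ccccc2)c(OCc2ccccc2)c1 | intermediate
10 | syringic acid (4-hydroxy-3,5-dimethoxybenzoic acid) | COc1cc(C(=O)O)cc(OC)c1O | starting material
11 | benzyl 4-(benzyloxy)-3,5-dimethoxybenzoate | COc1cc(C(=O)OCc2ccccc2)cc(OC)c1OCc1ccccc1 | intermediate
12 | 4-(benzyloxy)-3,5-dimethoxybenzoic acid | COc1cc(C(=O)O)cc(OC)c1OCc1ccccc1 | intermediate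
13 | (R)-3-[3,4-bis(benzyloxy)phenyl]-3-[3,5-bis(benzyloxy)-2-vinylphenoxy]prop-1-en-2-yl 4-(benzyloxy)-3,5-dimethoxybenzoate | C=Cc1c(OCc2ccccc2)cc(OCc2ccccc2)cc1O[C@@H](C(=C)OC(=O)c1cc(OC)c(OCc2ccccc2)c(OC)c1)c1ccc(OCc2ccccc2)c(OCc2ccccc2)c1 | intermediate
14 | (2R)-5,7-bis(benzyloxy)-2-[3,4-bis(benzyloxy)phenyl]-2H-chromen-3-yl 4-(benzyloxy)-3,5-dimethoxybenzoate | COc1cc(C(=O)OC2=Cc3c(OCc4ccccc4)cc(OCc4ccccc4)cc3O[C@@H]2c2ccc(OCc3ccccc3)c(OCc3ccccc3)c2)cc(OC)c1OCc1ccccc1 | intermediate
15 | (2R,3R)-2-(3,4-dihydroxyphenyl)-5,7-dihydroxychroman-3-yl 4-hydroxy-3,5-dimethoxybenzoate | COc1cc(C(=O)O[C@@H]2Cc3c(O)cc(O)cc3O[C@@H]2c2ccc(O)c(O)c2)cc(OC)c1O | target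

Total step count: 9.
Longest linear sequence: 6 steps (steps 3, 4, 5, 7, 8, 9 from 4; the ring A branch through steps 1, 2, 5, 7, 8, 9 is equally long).

Steps most likely to fail

1. Step 8, ring-closing metathesis. The enol ester is the least precedented partner. Once loaded on the 2,6-dioxygenated styrene, the catalyst may rest as an oxygen-chelated arylidene that closes only slowly onto the electron-poor, geminally substituted enol ester. Intermolecular stilbene formation, catalyst decay or hydride-mediated double-bond migration could then win. The fallback keeps a metathesis but removes the enol ester from it and uses the established flavan-3-ol sequence. It sets out from 9. Semihydrogenation of the alkyne (H2, Pd/CaCO3 poisoned with Pb(OAc)2, quinoline, EtOAc) should give (S)-1,5-bis(benzyloxy)-3-{1-[3,4-bis(benzyloxy)phenyl]allyloxy}-2-vinylbenzene F1. Ring-closing metathesis of its two monosubstituted alkenes with (H2IMes)(PCy3)Cl2Ru=CHPh should give the flav-3-ene (2S)-5,7-bis(benzyloxy)-2-[3,4-bis(benzyloxy)phenyl]-2H-chromene F2. Hydroboration–oxidation (BH3·THF; NaOH, H2O2), with boron adding to C3 on the face away from the C2 aryl group, should give the 2,3-trans alcohol (2R,3S)-5,7-bis(benzyloxy)-2-[3,4-bis(benzyloxy)phenyl]chroman-3-ol F3. Dess–Martin oxidation should give (2R)-5,7-bis(benzyloxy)-2-[3,4-bis(benzyloxy)phenyl]chroman-3-one F4. Reduction with Li[(s-Bu)3BH] and LiBr in THF at −78 °C should give the cis alcohol (2R,3R)-5,7-bis(benzyloxy)-2-[3,4-bis(benzyloxy)phenyl]chroman-3-ol F5. Esterification with 12 (EDC·HCl, DMAP, CH2Cl2) should give (2R,3R)-5,7-bis(benzyloxy)-2-[3,4-bis(benzyloxy)phenyl]chroman-3-yl 4-(benzyloxy)-3,5-dimethoxybenzoate F6. Hydrogenolysis (H2, Pd(OH)2/C, THF–MeOH) then comes back to the route at 15. This detour fixes C3 by hydride delivery, so it would also serve if the face selectivity of step 9 were poor.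

2. Step 7, hydro-acyloxylation. The electron-rich styrene may be consumed by acid-promoted addition or oligomerization or by ruthenium-mediated enyne reactions before the carboxylate adds to the alkyne. The fallback brings in the vinyl group last and sets out from 8. Mitsunobu etherification with aldehyde 2 in place of 3 (PPh3, DIAD, toluene) should give (S)-2,4-bis(benzyloxy)-6-{1-[3,4-bis(benzyloxy)phenyl]prop-2-yn-1-yloxy}benzaldehyde F7. The ruthenium-catalysed addition of 12 then runs with no alkene present and should give (R)-3-[3,4-bis(benzyloxy)phenyl]-3-[3,5-bis(benzyloxy)-2-formylphenoxy]prop-1-en-2-yl 4-(benzyloxy)-3,5-dimethoxybenzoate F8. Non-basic methylenation of the aldehyde (CH2I2, Zn, Ti(OiPr)4, THF; Takai conditions, which leave esters untouched) comes back to the route at 13. This does not cure carboxylate attack at the terminal alkyne carbon; in that case the detour from 9 described under step 8 applies.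

3. Step 5, Mitsunobu etherification. Partial ionization of the oxyphosphonium intermediate at the electron-rich benzylic, propargylic carbon would erode the enantiomeric purity of C2, and SN2' attack would give an allenyl ether. The fallback sets C2 by ligand control in a copper-catalysed enantioselective propargylic etherification and sets out from 8. Acetylation (Ac2O, pyridine, DMAP) should give (R)-1-[3,4-bis(benzyloxy)phenyl]prop-2-yn-1-yl acetate F9. Cu(OTf)·0.5C6H6 with a chiral pybox ligand and iPr2NEt in a non-nucleophilic solvent should couple it with phenol 3 through a copper allenylidene, the ligand antipode being chosen to give the S ether, and this comes back to the route at 9. Because the carbinol configuration is erased in the allenylidene, the racemate of the acetate would serve equally.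

Further compounds
F1 | step 8 | (S)-1,5-bis(benzyloxy)-3-{1-[3,4-bis(benzyloxy)phenyl]allyloxy}-2-vinylbenzene | C=Cc1c(OCc2ccccc2)cc(OCc2ccccc2)cc1O[C@@H](C=C)c1ccc(OCc2ccccc2)c(OCc2ccccc2)c1
F2 | step 8 | (2S)-5,7-bis(benzyloxy)-2-[3,4-bis(benzyloxy)phenyl]-2H-chromene | C1=Cc2c(OCc3ccccc3)cc(OCc3ccccc3)cc2O[C@@H]1c1ccc(OCc2ccccc2)c(OCc2ccccc2)c1
F3 | step 8 | (2R,3S)-5,7-bis(benzyloxy)-2-[3,4-bis(benzyloxy)phenyl]chroman-3-ol | O[C@H]1Cc2c(OCc3ccccc3)cc(OCc3ccccc3)cc2O[C@@H]1c1ccc(OCc2ccccc2)c(OCc2ccccc2)c1
F4 | step 8 | (2R)-5,7-bis(benzyloxy)-2-[3,4-bis(benzyloxy)phenyl]chroman-3-one | O=C1Cc2c(OCc3ccccc3)cc(OCc3ccccc3)cc2O[C@@H]1c1ccc(OCc2ccccc2)c(OCc2ccccc2)c1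
F5 | step 8 | (2R,3R)-5,7-bis(benzyloxy)-2-[3,4-bis(benzyloxy)phenyl]chroman-3-ol | O[C@@H]1Cc2c(OCc3ccccc3)cc(OCc3ccccc3)cc2O[C@@H]1c1ccc(OCc2ccccc2)c(OCc2ccccc2)c1
F6 | step 8 | (2R,3R)-5,7-bis(benzyloxy)-2-[3,4-bis(benzyloxy)phenyl]chroman-3-yl 4-(benzyloxy)-3,5-dimethoxybenzoate | COc1cc(C(=O)O[C@@H]2Cc3c(OCc4ccccc4)cc(OCc4ccccc4)cc3O[C@@H]2c2ccc(OCc3ccccc3)c(OCc3ccccc3)c2)cc(OC)c1OCc1ccccc1
F7 | step 7 | (S)-2,4-bis(benzyloxy)-6-{1-[3,4-bis(benzyloxy)phenyl]prop-2-yn-1-yloxy}benzaldehyde | O=Cc1c(OCc2ccccc2)cc(OCc2ccccc2)cc1O[C@@H](C#C)c1ccc(OCc2ccccc2)c(OCc2ccccc2)c1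
F8 | step 7 | (R)-3-[3,4-bis(benzyloxy)phenyl]-3-[3,5-bis(benzyloxy)-2-formylphenoxy]prop-1-en-2-yl 4-(benzyloxy)-3,5-dimethoxybenzoate | O=Cc1c(OCc2ccccc2)cc(OCc2ccccc2)cc1O[C@@H](C(=C)OC(=O)c1cc(OC)c(OCc2ccccc2)c(OC)c1)c1ccc(OCc2ccccc2)c(OCc2ccccc2)c1
F9 | step 5 | (R)-1-[3,4-bis(benzyloxy)phenyl]prop-2-yn-1-yl acetate | CC(=O)O[C@H](C#C)c1ccc(OCc2ccccc2)c(OCc2ccccc2)c1
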